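The runs were generated by integration for an exercise; noise was put on by code.

Late in both earlier runs D keeps climbing while Q moves little beside it, so from then on each new D seems to cost two Z: its own and the one that replaces the Q it consumed.

the same everywhere: Z 0.0475 M; L 10 mM; X 2.5 mM
- dawn: E 0.025 M; run made earlier
- summer: E 0.038 M; run made earlier
- Wednesday's: E 0.050 M; time 25 d
- Sunday's: E 0.050 M; time 40 d

| run | time / d | G / % | Q / % | E / % | D / % |
|---|---|---|---|---|---|
| dawn | 2.08 | 1.3 | 8.8 | 78.4 | 3.0 |
| dawn | 3.00 | 1.2 | 13.6 | 70.0 | 6.0 |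
| dawn | 6.00 | 5.0 | 17.4 | 51.9 | 15.2 |
| dawn | 10.0 | 7.9 | 18.1 | 37.2 | 30.9 |
| dawn | 15.0 | 7.3 | 17.7 | 25.1 | 44.2 |
| dawn | 25.0 | 10.2 | 14.3 | 14.1 | 61.2 |
| summer | 2.08 | 0.9 | 8.3 | 76.3 | 3.6 |
| summer | 3.00 | 3.1 | 11.2 | 69.1 | 4.7 |
| summer | 6.00 | 1.8 | 18.4 | 51.6 | 14.7 |
| summer | 10.0 | 6.9 | 21.9 | 38.5 | 27.2 |
| summer | 15.0 | 9.1 | 19.1 | 29.3 | 35.9 |
| summer | 25.0 | 14.1 | 19.9 | 17.6 | 47.4 |

(standard deviation of a reading: 1 percentage point)

* which of these there is most of at the end, counted by the E in it, Wednesday's (G / E / D / Q)
* which of these there is most of at the end, counted by the E in it, Sunday's (G / E / D / Q)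
* how much there is at the end of the one of these that leads, in percent of the E charged: Wednesday's
* how much there is at the end of the one of these that leads, in percent of the E charged: Sunday's



Count everything as fractions of the E charged. If Z goes in once for Q and twice for D, as the forecast also takes it, then Q plus two D can't pass the ratio of Z to E charged, 0.950 in both new flasks. With no Q, that caps D at 47.5%. But Q stands, so subtract the dawn run's last reading of it, 14.3%, and share out the rest at two Z per D. This is the Z ceiling: 40.3%, good as a bound while Q stays at or above that reading.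

Now from below, my own reckoning. Between 10.0 d and 15.0 d in the dawn run, D takes 0.0274 d⁻¹ of the free Z, a pseudo-first-order rate read from the mean Q and mean Z of that stretch. Scale it to the new E charge, use the Q of the ceiling, and count two Z per D: Z then has a mean life of 11.4 d. Start from what the summer readings leave at 6.00 d, let that Z decay, and subtract the summer run's high Q reading, 21.9%. This floor, an estimate and no proof, puts D near 32.1% in Wednesday's flask and 35.4% in Sunday's. Wednesday's floor stands above the summer run's last E, Q and G, so I expect D to lead there, and Sunday's floor is higher.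

The forecast names D for Wednesday's flask and D for Sunday's, at 35% and 38%, each inside its bracket. Its ground: “Z is nearly gone by about 20 d”.

D leads both flasks: Wednesday's gives 34.8%, Sunday's 36.8%.

    E + L ⇌ L + J (K = 0.390, k = 1.90 × 10⁻⁴ M⁻¹ s⁻¹)
    J → G (k = 8.20 × 10⁻⁷ s⁻¹)
    Z + X + J → X + Q (k = 0.0700 M⁻² s⁻¹)
    Z + Q → D (k = 7.00 × 10⁻⁵ M⁻¹ s⁻¹)

The depletion of Z is the main reason D stops short: with Z held, Wednesday's D reaches 79.0% instead of 34.8%. Z, the limiting reagent, is down to 4.6% of its charge in Wednesday's flask and 0.90% in Sunday's, with D under the ceiling. At a Z charge of 0.0414 M, Wednesday's D has moved 6 points, past the forecast's low end of 30%.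

In the neighbour of Wednesday's charged with 0.081 M of Z, the ceiling lifts to 73.8%. That flask gives D 64.5%, with 13% of its Z still free.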